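The route rests on disconnecting C2=C3 of a flav-2-ene that stands in for ring C of the upper unit. In ring C (O1, C2, C3, C4, C4a, C8a) the O1–C2–ring B fragment has the oxidation level of a 4-hydroxybenzoate ester of the ring A phenol oxygen O1. Ring B therefore arrives by acylation, and a titanium ethylidene joins the ester carbon (C2) to the inner carbon of a C4 vinyl group (C3). This closes ring C in one operation and leaves the C4 stereocentre, which already carries ring D, untouched. The precursor is a ring A aryl 4-benzyloxybenzoate bearing an ortho (1R)-1-(epicatechin-8-yl)allyl group, fully benzylated.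

Key step: step 12

Remark: the sense of induction of the chiral carbene–copper catalyst in step 9 is not asserted; a trial shows which enantiomer of the imidazolium salt favours the (R) methine.

Step 1
Reactants: 1 (−)-epicatechin
Product: 2 5,7,3',4'-tetra-O-benzyl-(−)-epicatechin
Conditions: BnBr (4.4 equiv), K2CO3, DMF, 0 °C to rt, Ar
Reagents that add atoms: benzyl bromide, BrCc1ccccc1
Why: Williamson etherification in which K2CO3 deprotonates only the four phenols, the mild base at or below room temperature avoiding ring-opening epimerisation at C2 and leaving the C3 alcohol free.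

Step 2
Reactants: 2 5,7,3',4'-tetra-O-benzyl-(−)-epicatechin
Product: 3 8-bromo-5,7,3',4'-tetra-O-benzyl-(−)-epicatechin
Conditions: NBS (1.0 equiv), CH2Cl2, −78 °C to rt
Reagents that add atoms: N-bromosuccinimide, O=C1CCC(=O)N1Br
Why: Electrophilic aromatic bromination of the most electron-rich ring, which for 5,7-di-O-benzyl flavan-3-ols should take place at C8 in preference to C6 and does not touch the stereocentres.

Step 3
Reactants: 3 8-bromo-5,7,3',4'-tetra-O-benzyl-(−)-epicatechin
Product: 4 8-bromo-3,5,7,3',4'-penta-O-benzyl-(−)-epicatechin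
Conditions: NaH, BnBr, Bu4NI (cat.), DMF, 0 °C to rt
Reagents that add atoms: benzyl bromide, BrCc1ccccc1
Why: Williamson etherification of the secondary alkoxide, safe for C2 because no free phenoxide remains to open the pyran ring.

Step 4
Reactants: 5 2,4,6-trihydroxybenzaldehyde
Product: 6 2,4-bis(benzyloxy)-6-hydroxybenzaldehyde
Conditions: BnBr (2.05 equiv), K2CO3, DMF, 0 °C to rt
Reagents that add atoms: benzyl bromide, BrCc1ccccc1
Why: Selective Williamson etherification in which the hydroxyl hydrogen-bonded to the aldehyde is the least nucleophilic and stays free, which fixes without ambiguity the oxygen that later becomes O1.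

Step 5
Reactants: 6 2,4-bis(benzyloxy)-6-hydroxybenzaldehyde
Product: 7 2-(allyloxy)-4,6-bis(benzyloxy)benzaldehyde
Conditions: allyl bromide, K2CO3, DMF, 50 °C
Reagents that add atoms: allyl bromide, C=CCBr
Why: Williamson allylation of the chelated phenol under slightly more forcing conditions, installing a mask that is orthogonal to benzyl ethers and far below the temperature of a Claisen rearrangement.

Step 6
Reactants: 7 2-(allyloxy)-4,6-bis(benzyloxy)benzaldehyde
Product: 8 ethyl (E)-3-[2-(allyloxy)-4,6-bis(benzyloxy)phenyl]prop-2-enoate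
Conditions: (EtO)2P(O)CH2CO2Et, NaH, THF, 0 °C to 40 °C
Reagents that add atoms: triethyl phosphonoacetate, CCOC(=O)CP(=O)(OCC)OCC
Why: Horner–Wadsworth–Emmons olefination with a stabilised phosphonate, which should give the E-cinnamate under thermodynamic control of the oxaphosphetane.

Step 7
Reactants: 8 ethyl (E)-3-[2-(allyloxy)-4,6-bis(benzyloxy)phenyl]prop-2-enoate
Product: 9 (E)-3-[2-(allyloxy)-4,6-bis(benzyloxy)phenyl]prop-2-en-1-ol
Conditions: i-Bu2AlH (2.2 equiv), CH2Cl2, −78 °C; Rochelle salt work-up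
Reagents that add atoms: none
Why: 1,2-Reduction of the enoate by i-Bu2AlH at low temperature gives the allylic alcohol without touching the alkenes or the ethers.

Step 8
Reactants: 9 (E)-3-[2-(allyloxy)-4,6-bis(benzyloxy)phenyl]prop-2-en-1-ol
Product: 10 (E)-3-[2-(allyloxy)-4,6-bis(benzyloxy)phenyl]prop-2-enyl diethyl phosphate
Conditions: ClP(O)(OEt)2, Et3N, DMAP (cat.), CH2Cl2, 0 °C; used without chromatography
Reagents that add atoms: diethyl chlorophosphate, CCOP(=O)(Cl)OCC
Why: O-Phosphorylation of the primary allylic alcohol gives a leaving group suited to copper-catalysed substitution, the electron-rich cinnamyl phosphate being kept cold and base-buffered to prevent ionisation.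

Step 9
Reactants: 4 8-bromo-3,5,7,3',4'-penta-O-benzyl-(−)-epicatechin; 10 (E)-3-[2-(allyloxy)-4,6-bis(benzyloxy)phenyl]prop-2-enyl diethyl phosphate
Product: 13 8-[(1R)-1-(2-allyloxy-4,6-dibenzyloxyphenyl)prop-2-enyl]-3,5,7,3',4'-penta-O-benzyl-(−)-epicatechin, via 8-lithio-penta-O-benzylepicatechin 11 (not isolated), via penta-O-benzylepicatechin-8-ylmagnesium bromide 12 (not isolated)
Conditions: 4 (1.3 equiv), t-BuLi (2 equiv per 4), THF, −78 °C; MgBr2·OEt2, −78 to 0 °C; then 10, CuCl (5 mol%), trans-1,3-bis(2-methoxybenzyl)-4,5-diphenyl-4,5-dihydro-1H-imidazol-3-ium chloride (6 mol%, the enantiomer that gives the (R) methine), CH2Cl2/Et2O, −78 to −40 °C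
Reagents that add atoms: none
Why: Copper/chiral N-heterocyclic-carbene-catalysed asymmetric allylic arylation (SN2′) in which the aryl–copper species adds to the γ-carbon of the E-allylic phosphate and the carbene ligand selects the alkene face, so the (R) diarylmethine (the later C4, 4β) is set by the catalyst and not by the remote centres of 12.

Step 10
Reactants: 13 8-[(1R)-1-(2-allyloxy-4,6-dibenzyloxyphenyl)prop-2-enyl]-3,5,7,3',4'-penta-O-benzyl-(−)-epicatechin
Product: 14 8-[(1R)-1-(2,4-dibenzyloxy-6-hydroxyphenyl)prop-2-enyl]-3,5,7,3',4'-penta-O-benzyl-(−)-epicatechin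
Conditions: Pd(PPh3)4 (5 mol%), morpholine, THF, rt
Reagents that add atoms: none
Why: Tsuji–Trost deallylation in which zerovalent palladium ionises only the aryl allyl ether to a π-allyl complex that morpholine captures, while the 1,1-diarylpropene has no leaving group and the neutral conditions spare the acid-sensitive diarylmethine and the benzyl ethers.

Step 11
Reactants: 14 8-[(1R)-1-(2,4-dibenzyloxy-6-hydroxyphenyl)prop-2-enyl]-3,5,7,3',4'-penta-O-benzyl-(−)-epicatechin; 15 4-benzyloxybenzoic acid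
Product: 16 3,5-dibenzyloxy-2-[(1R)-1-(3,5,7,3',4'-penta-O-benzylepicatechin-8-yl)prop-2-enyl]phenyl 4-benzyloxybenzoate
Conditions: DCC, DMAP, CH2Cl2, rt
Reagents that add atoms: none
Why: Steglich esterification of the only free hydroxyl (the ring A phenol that becomes O1) under neutral conditions that cannot epimerise the diarylmethine.

Step 12
Reactants: 16 3,5-dibenzyloxy-2-[(1R)-1-(3,5,7,3',4'-penta-O-benzylepicatechin-8-yl)prop-2-enyl]phenyl 4-benzyloxybenzoate
Product: 17 (4R)-5,7-dibenzyloxy-2-(4-benzyloxyphenyl)-4-(3,5,7,3',4'-penta-O-benzylepicatechin-8-yl)-4H-chromene (4β-aryl flav-2-ene)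
Conditions: TiCl4, TMEDA, Zn, PbCl2 (cat.), CH3CHBr2, THF/CH2Cl2, 0 to 65 °C; K2CO3 work-up, Et3N-deactivated SiO2
Reagents that add atoms: none
Why: The titanium ethylidene formed from CH3CHBr2, Zn/PbCl2 and TiCl4–TMEDA exchanges with the terminal alkene of 16 by [2+2] addition and cycloreversion, releasing propene and placing titanium on the future C3; this alkylidene then adds across the neighbouring ester C=O and the oxatitanacyclobutane collapses to the C2=C3 enol ether and a titanium oxide (ester ethylidenation followed by enol ether–olefin metathesis would end at the same product). The closest known reaction type is the cyclisation of olefinic esters to cyclic enol ethers with titanium alkylidenes of this kind. Ring C closes as a six-membered ring by 6-exo-trig attack of the C3 alkylidene on the ester carbonyl, the two reacting arms being held ortho to each other on ring A. No stereocentre is created, and C4 is carried through unchanged because the reagent is neither basic nor protic and so leaves the doubly benzylic, allylic C4–H alone. The selectivity needed is ring closure over plain alkylidenation of the ester, which the ethylidene (not methylidene) reagent, the ortho arrangement on ring A and the two aryl groups on C4 should secure.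

Step 13
Reactants: 17 (4R)-5,7-dibenzyloxy-2-(4-benzyloxyphenyl)-4-(3,5,7,3',4'-penta-O-benzylepicatechin-8-yl)-4H-chromene
Product: 19 5,7,4'-tri-O-benzyl-(−)-epiafzelechin-(4β→8)-3,5,7,3',4'-penta-O-benzyl-(−)-epicatechin, via 2α,3α-epoxyflavan 18 (not isolated)
Conditions: DMDO (acetone), CH2Cl2, −78 to −20 °C; evaporate cold; LiBHEt3, THF, −78 to 0 °C; then H2O
Reagents that add atoms: dimethyldioxirane, CC1(C)OO1
Why: Epoxidation of the enol ether by DMDO should occur on the α face, anti to ring D held pseudoaxial at C4 by the peri 5-benzyloxy group (3,4-trans), and LiBHEt3 then opens the glycal-type epoxide at the acetal-like C2 by SN2 with inversion, placing H-2 on the β face and giving the 2,3-cis (2R,3R,4R) pattern.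

Step 14
Reactants: 19 5,7,4'-tri-O-benzyl-(−)-epiafzelechin-(4β→8)-3,5,7,3',4'-penta-O-benzyl-(−)-epicatechin
Product: 20 (−)-epiafzelechin-(4β→8)-(−)-epicatechin
Conditions: H2 (1 atm), Pd(OH)2/C, THF/MeOH/H2O, rt
Reagents that add atoms: none
Why: Catalytic hydrogenolysis of the eight benzyl ethers under neutral conditions at atmospheric pressure, the usual last step for benzylated proanthocyanidins, which should leave the ring C–O bonds and the C4–C8 bond intact.

Compound list
1 | (−)-epicatechin, (2R,3R) | Oc1cc(O)c2c(c1)O[C@H](c1ccc(O)c(O)c1)[C@H](O)C2 | starting material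
2 | 5,7,3',4'-tetra-O-benzyl-(−)-epicatechin, (2R,3R) | c1c(OCc2ccccc2)cc(OCc2ccccc2)c2c1O[C@H](c1ccc(OCc3ccccc3)c(OCc3ccccc3)c1)[C@H](O)C2 | intermediate
3 | 8-bromo-5,7,3',4'-tetra-O-benzyl-(−)-epicatechin, (2R,3R) | Brc1c(OCc2ccccc2)cc(OCc2ccccc2)c2c1O[C@H](c1ccc(OCc3ccccc3)c(OCc3ccccc3)c1)[C@H](O)C2 | intermediate
4 | 8-bromo-3,5,7,3',4'-penta-O-benzyl-(−)-epicatechin, (2R,3R) | Brc1c(OCc2ccccc2)cc(OCc2ccccc2)c2c1O[C@H](c1ccc(OCc3ccccc3)c(OCc3ccccc3)c1)[C@H](OCc1ccccc1)C2 | intermediate
5 | 2,4,6-trihydroxybenzaldehyde | O=Cc1c(O)cc(O)cc1O | starting material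
6 | 2,4-bis(benzyloxy)-6-hydroxybenzaldehyde | O=Cc1c(O)cc(OCc2ccccc2)cc1OCc1ccccc1 | intermediate
7 | 2-(allyloxy)-4,6-bis(benzyloxy)benzaldehyde | O=Cc1c(OCC=C)cc(OCc2ccccc2)cc1OCc1ccccc1 | intermediate
8 | ethyl (E)-3-[2-(allyloxy)-4,6-bis(benzyloxy)phenyl]prop-2-enoate | CCOC(=O)/C=C/c1c(OCC=C)cc(OCc2ccccc2)cc1OCc1ccccc1 | intermediate
9 | (E)-3-[2-(allyloxy)-4,6-bis(benzyloxy)phenyl]prop-2-en-1-ol | OC/C=C/c1c(OCC=C)cc(OCc2ccccc2)cc1OCc1ccccc1 | intermediate
10 | (E)-3-[2-(allyloxy)-4,6-bis(benzyloxy)phenyl]prop-2-enyl diethyl phosphate | CCOP(=O)(OCC)OC/C=C/c1c(OCC=C)cc(OCc2ccccc2)cc1OCc1ccccc1 | intermediate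
11 | 8-lithio-3,5,7,3',4'-penta-O-benzyl-(−)-epicatechin | [Li]c1c(OCc2ccccc2)cc(OCc2ccccc2)c2c1O[C@H](c1ccc(OCc3ccccc3)c(OCc3ccccc3)c1)[C@H](OCc1ccccc1)C2 | intermediate
12 | (3,5,7,3',4'-penta-O-benzylepicatechin-8-yl)magnesium bromide | Br[Mg]c1c(OCc2ccccc2)cc(OCc2ccccc2)c2c1O[C@H](c1ccc(OCc3ccccc3)c(OCc3ccccc3)c1)[C@H](OCc1ccccc1)C2 | intermediate
13 | 8-[(1R)-1-(2-allyloxy-4,6-dibenzyloxyphenyl)prop-2-enyl]-3,5,7,3',4'-penta-O-benzyl-(−)-epicatechin | C=CCOc1cc(OCc2ccccc2)cc(OCc2ccccc2)c1[C@H](c1c(OCc2ccccc2)cc(OCc2ccccc2)c2c1O[C@H](c1ccc(OCc3ccccc3)c(OCc3ccccc3)c1)[C@H](OCc1ccccc1)C2)C=C | intermediate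
14 | 8-[(1R)-1-(2,4-dibenzyloxy-6-hydroxyphenyl)prop-2-enyl]-3,5,7,3',4'-penta-O-benzyl-(−)-epicatechin | Oc1cc(OCc2ccccc2)cc(OCc2ccccc2)c1[C@H](c1c(OCc2ccccc2)cc(OCc2ccccc2)c2c1O[C@H](c1ccc(OCc3ccccc3)c(OCc3ccccc3)c1)[C@H](OCc1ccccc1)C2)C=C | intermediate
15 | 4-benzyloxybenzoic acid | OC(=O)c1ccc(OCc2ccccc2)cc1 | starting material
16 | 3,5-dibenzyloxy-2-[(1R)-1-(3,5,7,3',4'-penta-O-benzylepicatechin-8-yl)prop-2-enyl]phenyl 4-benzyloxybenzoate (key-step precursor) | O=C(Oc1cc(OCc2ccccc2)cc(OCc2ccccc2)c1[C@H](c1c(OCc2ccccc2)cc(OCc2ccccc2)c2c1O[C@H](c1ccc(OCc3ccccc3)c(OCc3ccccc3)c1)[C@H](OCc1ccccc1)C2)C=C)c1ccc(OCc2ccccc2)cc1 | intermediate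
17 | (4R)-5,7-dibenzyloxy-2-(4-benzyloxyphenyl)-4-(3,5,7,3',4'-penta-O-benzylepicatechin-8-yl)-4H-chromene (key-step product) | O(Cc1ccccc1)c1ccc(cc1)C1=C[C@@H](c2c(OCc3ccccc3)cc(OCc3ccccc3)c3c2O[C@H](c2ccc(OCc4ccccc4)c(OCc4ccccc4)c2)[C@H](OCc2ccccc2)C3)c2c(OCc3ccccc3)cc(OCc3ccccc3)cc2O1 | intermediate
18 | 2α,3α-epoxide of 17 (epoxide oxygen anti to ring D, 4β-aryl) | O(Cc1ccccc1)c1ccc(cc1)[C@]12Oc3cc(OCc4ccccc4)cc(OCc4ccccc4)c3[C@H](c3c(OCc4ccccc4)cc(OCc4ccccc4)c4c3O[C@H](c3ccc(OCc5ccccc5)c(OCc5ccccc5)c3)[C@H](OCc3ccccc3)C4)[C@H]1O2 | intermediate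
19 | 5,7,4'-tri-O-benzyl-(−)-epiafzelechin-(4β→8)-3,5,7,3',4'-penta-O-benzyl-(−)-epicatechin, upper unit (2R,3R,4R) with free 3-OH, lower unit (2R,3R) | O(Cc1ccccc1)c1ccc(cc1)[C@H]1Oc2cc(OCc3ccccc3)cc(OCc3ccccc3)c2[C@H](c2c(OCc3ccccc3)cc(OCc3ccccc3)c3c2O[C@H](c2ccc(OCc4ccccc4)c(OCc4ccccc4)c2)[C@H](OCc2ccccc2)C3)[C@H]1O | intermediate
20 | (−)-epiafzelechin-(4β→8)-(−)-epicatechin, upper unit (2R,3R,4R), lower unit (2R,3R) | Oc1ccc([C@H]2Oc3cc(O)cc(O)c3[C@H](c3c(O)cc(O)c4c3O[C@H](c3ccc(O)c(O)c3)[C@H](O)C4)[C@H]2O)cc1 | target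

Total step count: 14. Longest linear sequence: 11 steps (steps 4 to 14, from 2,4,6-trihydroxybenzaldehyde); the epicatechin branch joins at step 9 after 3 steps.

Steps most likely to fail

Step 12 (key step). The ester may simply be ethylidenated without ring closure, or the acid- and air-sensitive 4H-chromene may isomerise or oxidise during isolation. The fallback separates the two events and sets out from 16. Methylenation of the ester carbonyl with the Tebbe reagent Cp2Ti(μ-Cl)(μ-CH2)AlMe2 (THF/pyridine, −40 °C to rt) should give the acyclic 1-aryl-vinyl aryl ether F6. Enol ether–olefin ring-closing metathesis then closes the six-membered ring, either with second-generation Grubbs catalyst RuCl2(=CHPh)(PCy3)(H2IMes) in benzene at 60 °C or with Mo(=CHCMe2Ph)(=N-2,6-i-Pr2C6H3)[OCMe(CF3)2]2 at rt, with loss of ethene. The fallback returns to the route at 17.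

Step 9. Both coupling partners carry two ortho oxygen substituents, so transfer of the aryl group to the γ-carbon may be slow; attack at the α-carbon (linear product), protonation of the organometallic or poor face selectivity could then take over. The fallback forms the same C–C bond intramolecularly and without a catalyst, at the price of stereocontrol at the methine. It sets out from 4 and proceeds as follows:
- Bromine–lithium exchange (t-BuLi, THF, −78 °C) and quenching with DMF should give the 8-carbaldehyde F1.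
- Horner–Wadsworth–Emmons olefination with triethyl phosphonoacetate gives the E-acrylate F2.
- i-Bu2AlH reduction gives the allylic alcohol F3.
- Mitsunobu etherification (PPh3, DIAD, THF, 0 °C) with commercial 3,5-bis(benzyloxy)phenol, Oc1cc(OCc2ccccc2)cc(OCc2ccccc2)c1, gives the aryl cinnamyl ether F4.
- Aromatic Claisen rearrangement (N,N-diethylaniline, 170 °C) moves the allyl unit to either of the two equivalent ortho positions with allylic inversion. This unmasks the phenol and gives 14 together with the methine epimer of 14 F5.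

The two are diastereomers because of the epicatechin unit and would be separated by chromatography. The fallback returns to the route at 14 and also bypasses step 10.

Step 13. The very electrophilic epoxide may open to the C2 oxocarbenium ion before hydride arrives. It could then rearrange by 1,2-hydride shift to the 3-ketone, or take up hydride on the wrong face and give the C2 epimer. The fallback sets the same two centres through an open-chain intermediate and sets out from 17:
- Dihydroxylation (OsO4 cat., NMO, acetone/H2O) on the face anti to ring D gives a 2-hydroxy hemiketal that opens to the α-hydroxy ketone F7, with the C3 hydroxyl already α and the ring A phenol free.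
- Chelation-controlled reduction with Zn(BH4)2 (Et2O, −20 °C) should give the anti-1,2-diol F8.
- Intramolecular Mitsunobu etherification (PPh3, DIAD, THF, 0 °C) lets the phenol displace the benzylic C2 hydroxyl with inversion, closing ring C as the 2,3-cis flavan-3-ol.

The fallback returns to the route at 19.

Further compounds
F1 | step 9 | 3,5,7,3',4'-penta-O-benzyl-(−)-epicatechin-8-carbaldehyde | O=Cc1c(OCc2ccccc2)cc(OCc2ccccc2)c2c1O[C@H](c1ccc(OCc3ccccc3)c(OCc3ccccc3)c1)[C@H](OCc1ccccc1)C2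
F2 | step 9 | ethyl (E)-3-(3,5,7,3',4'-penta-O-benzylepicatechin-8-yl)prop-2-enoate | CCOC(=O)/C=C/c1c(OCc2ccccc2)cc(OCc2ccccc2)c2c1O[C@H](c1ccc(OCc3ccccc3)c(OCc3ccccc3)c1)[C@H](OCc1ccccc1)C2
F3 | step 9 | (E)-3-(3,5,7,3',4'-penta-O-benzylepicatechin-8-yl)prop-2-en-1-ol | OC/C=C/c1c(OCc2ccccc2)cc(OCc2ccccc2)c2c1O[C@H](c1ccc(OCc3ccccc3)c(OCc3ccccc3)c1)[C@H](OCc1ccccc1)C2
F4 | step 9 | 3,5-bis(benzyloxy)phenyl (E)-3-(3,5,7,3',4'-penta-O-benzylepicatechin-8-yl)prop-2-enyl ether | C(/C=C/c1c(OCc2ccccc2)cc(OCc2ccccc2)c2c1O[C@H](c1ccc(OCc3ccccc3)c(OCc3ccccc3)c1)[C@H](OCc1ccccc1)C2)Oc1cc(OCc2ccccc2)cc(OCc2ccccc2)c1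
F5 | step 9 | 8-[(1S)-1-(2,4-dibenzyloxy-6-hydroxyphenyl)prop-2-enyl]-3,5,7,3',4'-penta-O-benzyl-(−)-epicatechin (methine epimer of 14) | Oc1cc(OCc2ccccc2)cc(OCc2ccccc2)c1[C@@H](c1c(OCc2ccccc2)cc(OCc2ccccc2)c2c1O[C@H](c1ccc(OCc3ccccc3)c(OCc3ccccc3)c1)[C@H](OCc1ccccc1)C2)C=C
F6 | step 12 | 3,5-dibenzyloxy-2-[(1R)-1-(3,5,7,3',4'-penta-O-benzylepicatechin-8-yl)prop-2-enyl]phenyl 1-(4-benzyloxyphenyl)vinyl ether | C=C(Oc1cc(OCc2ccccc2)cc(OCc2ccccc2)c1[C@H](c1c(OCc2ccccc2)cc(OCc2ccccc2)c2c1O[C@H](c1ccc(OCc3ccccc3)c(OCc3ccccc3)c1)[C@H](OCc1ccccc1)C2)C=C)c1ccc(OCc2ccccc2)cc1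
F7 | step 13 | (2R,3R)-1-(4-benzyloxyphenyl)-3-(2,4-dibenzyloxy-6-hydroxyphenyl)-2-hydroxy-3-(3,5,7,3',4'-penta-O-benzylepicatechin-8-yl)propan-1-one (open form of the 2-hydroxy hemiketal; C3 hydroxyl α, ring D β in flavan terms) | O=C(c1ccc(OCc2ccccc2)cc1)[C@H](O)[C@@H](c1c(OCc2ccccc2)cc(OCc2ccccc2)c2c1O[C@H](c1ccc(OCc3ccccc3)c(OCc3ccccc3)c1)[C@H](OCc1ccccc1)C2)c1c(OCc2ccccc2)cc(OCc2ccccc2)cc1O
F8 | step 13 | (1S,2R,3R)-1-(4-benzyloxyphenyl)-3-(2,4-dibenzyloxy-6-hydroxyphenyl)-3-(3,5,7,3',4'-penta-O-benzylepicatechin-8-yl)propane-1,2-diol (anti-1,2-diol) | O[C@@H](c1ccc(OCc2ccccc2)cc1)[C@H](O)[C@@H](c1c(OCc2ccccc2)cc(OCc2ccccc2)c2c1O[C@H](c1ccc(OCc3ccccc3)c(OCc3ccccc3)c1)[C@H](OCc1ccccc1)C2)c1c(OCc2ccccc2)cc(OCc2ccccc2)cc1O
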